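The trans-decalin is unravelled to an acyclic 2,8,10-undecatrienal. Ring B is read as the cyclohexene of an intramolecular Diels–Alder reaction: a C7=C8–C9=C10 diene, with C17 attached to C8 as CH2SiMe3, adds to a C5=C6 enal held by the C1–C4 chain. One Lewis-acid-promoted cycloaddition forms C6–C7 and C5–C10, closes rings A and B, creates the C10 quaternary centre and the trans C5/C10 fusion, and relays chirality from the C2 silyloxy carbon. The precursor is a tetrasubstituted E-dienyl allylsilane carrying the complete Z-enoate side chain. Afterwards the formyl activator is excised, protodesilylation gives the C8(17) methylene and 9α-H, and C2 is inverted by oxidation–reduction.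

Key step: step 12

Remark on numbering: labdane numbering is used for skeletal atoms throughout (C1–C10 decalin, C11–C16 side chain, C17 on C8, C20 angular methyl). The target is (13Z)-2β-acetoxylabda-8(17),13-dien-15-oic acid, (2R,5S,9S,10S).

Assumption: the Ti(OiPr)4/BINOL-catalysed addition of Chan's diene to aldehyde 4 is taken to follow its usual facial sense, so that (R)-BINOL delivers the (5S)-carbinol; if the sense proves opposite, (S)-BINOL is used.

Step 1
Reactants: 1 methyl 3,3-dimethylpent-4-enoate; 2 acrolein dimethyl acetal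
Product: 3 methyl (4E)-6,6-dimethoxy-3,3-dimethylhex-4-enoate
Conditions: second-generation Hoveyda–Grubbs catalyst RuCl2(H2IMes)(=CH-C6H4-2-OiPr) (5 mol%), 2 (4 equiv), CH2Cl2, 40 °C
Reagents that add atoms: none
Why: Olefin cross-metathesis between a vinyl group that cannot homodimerise (quaternary neighbour) and a fast-exchanging acrolein acetal is a selective pairing and should give the E-alkene under thermodynamic control.

Step 2
Reactants: 3 methyl (4E)-6,6-dimethoxy-3,3-dimethylhex-4-enoate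
Product: 4 (4E)-6,6-dimethoxy-3,3-dimethylhex-4-enal
Conditions: DIBAL-H (1.1 equiv), CH2Cl2, −78 °C; Rochelle salt work-up
Reagents that add atoms: none
Why: Partial ester reduction stops at the aluminium hemiacetal at −78 °C, and the acetal and alkene are inert to the hydride.

Step 3
Reactants: 4 (4E)-6,6-dimethoxy-3,3-dimethylhex-4-enal; 5 Chan's diene (1-methoxy-1,3-bis(trimethylsilyloxy)buta-1,3-diene)
Product: 7 methyl (5S,8E)-5-hydroxy-10,10-dimethoxy-7,7-dimethyl-3-oxodec-8-enoate, via bis-silylated aldol adduct 6 (not isolated)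
Conditions: Ti(OiPr)4 (8 mol%), (R)-BINOL (8 mol%), 4 Å MS, THF, −78 °C to rt; then PPTS, MeOH, 0 °C
Reagents that add atoms: none
Why: Catalytic enantioselective vinylogous Mukaiyama aldol addition, in which the chiral titanium–BINOL complex selects the aldehyde face and so sets C2 as the (S)-carbinol, while methanolic acid removes both silyl groups and leaves the dimethyl acetal unchanged.

Step 4
Reactants: 7 methyl (5S,8E)-5-hydroxy-10,10-dimethoxy-7,7-dimethyl-3-oxodec-8-enoate
Product: 8 methyl (5S,8E)-5-[(tert-butyldimethylsilyl)oxy]-10,10-dimethoxy-7,7-dimethyl-3-oxodec-8-enoate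
Conditions: TBSCl, imidazole, DMF, rt
Reagents that add atoms: tert-butyldimethylsilyl chloride, CC(C)(C)[Si](C)(C)Cl
Why: Standard silylation of the secondary alcohol blocks lactonisation and later oxa-Michael addition and provides the bulky group that directs step 12.

Step 5
Reactants: 8 methyl (5S,8E)-5-[(tert-butyldimethylsilyl)oxy]-10,10-dimethoxy-7,7-dimethyl-3-oxodec-8-enoate; 9 (4-iodobut-1-yn-1-yl)trimethylsilane
Product: 10 methyl (5S,8E)-5-[(tert-butyldimethylsilyl)oxy]-10,10-dimethoxy-7,7-dimethyl-3-oxo-2-[4-(trimethylsilyl)but-3-yn-1-yl]dec-8-enoate (mixture of epimers at the new centre)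
Conditions: K2CO3, acetone, reflux
Reagents that add atoms: none
Why: C-alkylation of the β-keto ester enolate with a primary iodide installs C11–C14, and the uncontrolled centre at C9 is erased in step 6.

Step 6
Reactants: 10 methyl (5S,8E)-5-[(tert-butyldimethylsilyl)oxy]-10,10-dimethoxy-7,7-dimethyl-3-oxo-2-[4-(trimethylsilyl)but-3-yn-1-yl]dec-8-enoate
Product: 12 methyl (2Z,5S,8E)-5-[(tert-butyldimethylsilyl)oxy]-10,10-dimethoxy-7,7-dimethyl-3-{[(trifluoromethyl)sulfonyl]oxy}-2-[4-(trimethylsilyl)but-3-yn-1-yl]deca-2,8-dienoate, via sodium enolate 11 (not isolated)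
Conditions: NaH, Et2O, 0 °C; then Tf2O, −78 to 0 °C
Reagents that add atoms: trifluoromethanesulfonic anhydride, O=S(=O)(OS(=O)(=O)C(F)(F)F)C(F)(F)F
Why: The sodium-chelated Z-enolate of the α-substituted β-keto ester is O-sulfonylated with retention, giving the enol triflate with OTf cis to the ester (stereodefined enol triflate formation).

Step 7
Reactants: 12 methyl (2Z,5S,8E)-5-[(tert-butyldimethylsilyl)oxy]-10,10-dimethoxy-7,7-dimethyl-3-{[(trifluoromethyl)sulfonyl]oxy}-2-[4-(trimethylsilyl)but-3-yn-1-yl]deca-2,8-dienoate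
Product: 13 methyl (2E,5S,8E)-5-[(tert-butyldimethylsilyl)oxy]-10,10-dimethoxy-3,7,7-trimethyl-2-[4-(trimethylsilyl)but-3-yn-1-yl]deca-2,8-dienoate
Conditions: MeZnCl (2 equiv), Pd(PPh3)4 (5 mol%), THF, 50 °C
Reagents that add atoms: methylzinc chloride, C[Zn]Cl
Why: Stereoretentive Negishi coupling replaces OTf by the C20 methyl, fixing the tetrasubstituted C9=C10 alkene with C20 cis to C8 and the C1 chain trans to C8.

Step 8
Reactants: 13 methyl (2E,5S,8E)-5-[(tert-butyldimethylsilyl)oxy]-10,10-dimethoxy-3,7,7-trimethyl-2-[4-(trimethylsilyl)but-3-yn-1-yl]deca-2,8-dienoate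
Product: 15 (2E,6S,8E)-6-[(tert-butyldimethylsilyl)oxy]-1,1-dimethoxy-4,4,8-trimethyl-10-methylidene-9-[4-(trimethylsilyl)but-3-yn-1-yl]-11-(trimethylsilyl)undeca-2,8-diene, via bis(silylmethyl) carbinol 14 (not isolated)
Conditions: TMSCH2MgCl (5 equiv), CeCl3 (5 equiv), THF, −78 °C to rt; aq. NH4Cl; then SiO2, CH2Cl2, rt
Reagents that add atoms: (trimethylsilyl)methylmagnesium chloride, C[Si](C)(C)C[Mg]Cl
Why: Double 1,2-addition of the non-basic organocerium reagent to the enoate ester followed by Peterson elimination of one β-silyl group on silica is the established ester-to-allylsilane conversion and turns C8 into the 2-(silylmethyl)diene carbon bearing C7 and C17.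

Step 9
Reactants: 15 (2E,6S,8E)-6-[(tert-butyldimethylsilyl)oxy]-1,1-dimethoxy-4,4,8-trimethyl-10-methylidene-9-[4-(trimethylsilyl)but-3-yn-1-yl]-11-(trimethylsilyl)undeca-2,8-diene
Product: 17 methyl (6E,9S,12E)-9-[(tert-butyldimethylsilyl)oxy]-14,14-dimethoxy-7,11,11-trimethyl-6-[3-(trimethylsilyl)prop-1-en-2-yl]tetradeca-6,12-dien-2-ynoate, via lithium acetylide 16 (not isolated)
Conditions: MeLi·LiBr (1.5 equiv), THF, 0 °C to rt; then ClCO2Me, −78 °C
Reagents that add atoms: methyl chloroformate, COC(=O)Cl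
Why: Methyllithium attacks only the alkynyl silicon, because an acetylide is the one good carbanion leaving group present, and the resulting acetylide is acylated by the chloroformate to the ynoate (C15).

Step 10
Reactants: 17 methyl (6E,9S,12E)-9-[(tert-butyldimethylsilyl)oxy]-14,14-dimethoxy-7,11,11-trimethyl-6-[3-(trimethylsilyl)prop-1-en-2-yl]tetradeca-6,12-dien-2-ynoate
Product: 19 methyl (2Z,6E,9S,12E)-9-[(tert-butyldimethylsilyl)oxy]-14,14-dimethoxy-3,7,11,11-tetramethyl-6-[3-(trimethylsilyl)prop-1-en-2-yl]tetradeca-2,6,12-trienoate, via alkenylcuprate 18 (not isolated)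
Conditions: Me2CuLi (from CuI and 2 MeLi, 1.5 equiv), THF, −78 °C; MeOH quench at −78 °C
Reagents that add atoms: lithium dimethylcuprate, [Li+].C[Cu-]C
Why: Syn carbocupration of the 2-ynoate and protonation of the alkenylcopper with retention at −78 °C place the new C16 methyl cis to H, which gives the 13Z enoate with the chain cis to the ester.

Step 11
Reactants: 19 methyl (2Z,6E,9S,12E)-9-[(tert-butyldimethylsilyl)oxy]-14,14-dimethoxy-3,7,11,11-tetramethyl-6-[3-(trimethylsilyl)prop-1-en-2-yl]tetradeca-2,6,12-trienoate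
Product: 20 methyl (2Z,6E,9S,12E)-9-[(tert-butyldimethylsilyl)oxy]-3,7,11,11-tetramethyl-14-oxo-6-[3-(trimethylsilyl)prop-1-en-2-yl]tetradeca-2,6,12-trienoate
Conditions: PPTS (10 mol%), acetone/H2O (20:1), rt
Reagents that add atoms: water, O
Why: The allylic acetal hydrolyses through a conjugated oxocarbenium ion under acid far too weak to protodesilylate the allylsilane or cleave the TBS ether.

Step 12
Reactants: 20 methyl (2Z,6E,9S,12E)-9-[(tert-butyldimethylsilyl)oxy]-3,7,11,11-tetramethyl-14-oxo-6-[3-(trimethylsilyl)prop-1-en-2-yl]tetradeca-2,6,12-trienoate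
Product: 21 methyl (13Z)-2α-[(tert-butyldimethylsilyl)oxy]-6α-formyl-17-(trimethylsilyl)labda-8,13-dien-15-oate (5α-H, 10β-CH3)
Conditions: Me2AlCl (2.5 equiv), CH2Cl2, −78 to −20 °C
Reagents that add atoms: none
Why: Me2AlCl, a proton-scavenging Lewis acid that tolerates the allylsilane, complexes the E-enal and lowers its LUMO so that a concerted, asynchronous [4+2] cycloaddition with the C7=C8–C9=C10 diene forms C5–C10 and C6–C7 at low temperature, below the onset of 1,5-hydrogen shifts of the cis-methyl diene; the closest known reaction type is the Lewis-acid-catalysed intramolecular Diels–Alder reaction of 2,8,10-undecatrienals to trans-fused octalins. Ring A closes through C5–C10 as a six-membered ring in the fused mode (the four-carbon tether C1–C4 joins diene terminus C10 to dienophile carbon C5 in a chair), and ring B is the cyclohexene created by the cycloaddition itself (C5–C10 and C6–C7 σ bonds, new C8=C9 π bond). C10 and C5 are set trans (10β-CH3, 5α-H) by the endo transition state of the E-enal together with the E geometry of C9=C10, which holds the tether outside and C20 inside, and the E-alkene geometry transfers suprafacially to give the 6α-formyl group, a centre erased in step 13. The absolute sense is relayed from C2: on the chair tether the OTBS group is equatorial because the axial position is syn-axial to both C20 and the axial C4 methyl, so the (S)-carbinol delivers the 5S,10S skeleton with a 2α-oxygen. The step needs endo/trans over exo/cis selectivity, which Lewis-acid complexation of the terminal formyl group favours, and chemoselectivity for the enal over the side-chain enoate, which is secured because the β,β-disubstituted enoate is unactivated by comparison and is held on the internal diene carbon C9 by only two methylene groups. The C4 gem-dimethyl group assists closure through the Thorpe–Ingold effect, and the CH2SiMe3 group on C8 raises the diene HOMO and biases it s-cis.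

Step 13
Reactants: 21 methyl (13Z)-2α-[(tert-butyldimethylsilyl)oxy]-6α-formyl-17-(trimethylsilyl)labda-8,13-dien-15-oate
Product: 22 methyl (13Z)-2α-[(tert-butyldimethylsilyl)oxy]-17-(trimethylsilyl)labda-8,13-dien-15-oate
Conditions: RhCl(PPh3)3 (1.2 equiv), PhCN, 130 °C
Reagents that add atoms: none
Why: Tsuji–Wilkinson decarbonylation (oxidative addition into the formyl C–H bond, CO extrusion, C–H reductive elimination) replaces the activating formyl group by hydrogen, so C6 becomes a plain CH2.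

Step 14
Reactants: 22 methyl (13Z)-2α-[(tert-butyldimethylsilyl)oxy]-17-(trimethylsilyl)labda-8,13-dien-15-oate
Product: 24 methyl (13Z)-2α-hydroxylabda-8(17),13-dien-15-oate, via exocyclic-alkene TBS ether 23 (not isolated)
Conditions: HCl (1.25 M in MeOH, 0.5 equiv), MeOH/CH2Cl2, 0 °C to rt
Reagents that add atoms: none
Why: Acid-mediated SE2' protodesilylation places the proton on C9 from the α-face, anti to the axial C20 methyl (9α-H, equatorial side chain), while the β-silyl cation at C8 collapses to the C8=C17 exocyclic alkene much faster than that alkene is reprotonated, and the same methanolic acid solvolyses the TBS ether.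

Step 15
Reactants: 24 methyl (13Z)-2α-hydroxylabda-8(17),13-dien-15-oate
Product: 25 methyl (13Z)-2-oxolabda-8(17),13-dien-15-oate
Conditions: Dess–Martin periodinane, NaHCO3, CH2Cl2, rt
Reagents that add atoms: none
Why: Mild Dess–Martin oxidation of the secondary alcohol removes the relay stereocentre without risk, since both α-carbons (C1, C3) adjoin quaternary carbons and no centre can epimerise.

Step 16
Reactants: 25 methyl (13Z)-2-oxolabda-8(17),13-dien-15-oate
Product: 26 methyl (13Z)-2β-hydroxylabda-8(17),13-dien-15-oate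
Conditions: L-Selectride (LiBH(s-Bu)3, 1.2 equiv), THF, −78 °C; NaOH/H2O2 work-up
Reagents that add atoms: none
Why: The bulky hydride attacks C2 from the α-face (equatorial approach) because the β-face is shielded by the two syn-axial methyl groups on C10 and C4, giving the axial 2β-alcohol, while the β,β-disubstituted enoate is spared at −78 °C.

Step 17
Reactants: 26 methyl (13Z)-2β-hydroxylabda-8(17),13-dien-15-oate
Product: 27 (13Z)-2β-hydroxylabda-8(17),13-dien-15-oic acid
Conditions: LiOH (5 equiv), THF/MeOH/H2O, 40 °C; then 1 M HCl to pH 3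
Reagents that add atoms: lithium hydroxide, [Li+].[OH-]
Why: Saponification of the methyl ester by acyl–oxygen cleavage should leave the Z-enoate geometry intact, because hydroxide does not generate the dienolate that would scramble it.

Step 18
Reactants: 27 (13Z)-2β-hydroxylabda-8(17),13-dien-15-oic acid
Product: 29 (13Z)-2β-acetoxylabda-8(17),13-dien-15-oic acid, via mixed acetic anhydride 28 (not isolated)
Conditions: Ac2O (5 equiv), DMAP (0.2 equiv), pyridine, 40 °C; then H2O/THF, rt
Reagents that add atoms: acetic anhydride, CC(=O)OC(C)=O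
Why: DMAP-catalysed acetylation overcomes the hindrance of the axial 2β-hydroxyl, and the mixed anhydride formed at the carboxyl group is hydrolysed selectively in the aqueous step to release the acid.

Compound list
1 | methyl 3,3-dimethylpent-4-enoate | C=CC(C)(C)CC(=O)OC | starting material
2 | acrolein dimethyl acetal (3,3-dimethoxyprop-1-ene) | C=CC(OC)OC | starting material
3 | methyl (4E)-6,6-dimethoxy-3,3-dimethylhex-4-enoate | COC(OC)/C=C/C(C)(C)CC(=O)OC | intermediate
4 | (4E)-6,6-dimethoxy-3,3-dimethylhex-4-enal | COC(OC)/C=C/C(C)(C)CC=O | intermediate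
5 | Chan's diene, 1-methoxy-1,3-bis(trimethylsilyloxy)buta-1,3-diene | COC(O[Si](C)(C)C)=CC(=C)O[Si](C)(C)C | starting material
6 | methyl (5S,8E)-10,10-dimethoxy-7,7-dimethyl-3,5-bis(trimethylsilyloxy)deca-2,8-dienoate (bis-silylated aldol adduct, not isolated) | COC(OC)/C=C/C(C)(C)C[C@H](O[Si](C)(C)C)CC(O[Si](C)(C)C)=CC(=O)OC | intermediate
7 | methyl (5S,8E)-5-hydroxy-10,10-dimethoxy-7,7-dimethyl-3-oxodec-8-enoate | COC(OC)/C=C/C(C)(C)C[C@H](O)CC(=O)CC(=O)OC | intermediate
8 | methyl (5S,8E)-5-[(tert-butyldimethylsilyl)oxy]-10,10-dimethoxy-7,7-dimethyl-3-oxodec-8-enoate | COC(OC)/C=C/C(C)(C)C[C@H](O[Si](C)(C)C(C)(C)C)CC(=O)CC(=O)OC | intermediate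
9 | (4-iodobut-1-yn-1-yl)trimethylsilane | C[Si](C)(C)C#CCCI | starting material
10 | methyl (5S,8E)-5-[(tert-butyldimethylsilyl)oxy]-10,10-dimethoxy-7,7-dimethyl-3-oxo-2-[4-(trimethylsilyl)but-3-yn-1-yl]dec-8-enoate (epimers at C2 of the chain) | COC(OC)/C=C/C(C)(C)C[C@H](O[Si](C)(C)C(C)(C)C)CC(=O)C(CCC#C[Si](C)(C)C)C(=O)OC | intermediate
11 | sodium (Z)-enolate of 10 (not isolated) | COC(OC)/C=C/C(C)(C)C[C@H](O[Si](C)(C)C(C)(C)C)C/C([O-])=C(\CCC#C[Si](C)(C)C)C(=O)OC.[Na+] | intermediate
12 | methyl (2Z,5S,8E)-5-[(tert-butyldimethylsilyl)oxy]-10,10-dimethoxy-7,7-dimethyl-3-{[(trifluoromethyl)sulfonyl]oxy}-2-[4-(trimethylsilyl)but-3-yn-1-yl]deca-2,8-dienoate | COC(OC)/C=C/C(C)(C)C[C@H](O[Si](C)(C)C(C)(C)C)C/C(OS(=O)(=O)C(F)(F)F)=C(\CCC#C[Si](C)(C)C)C(=O)OC | intermediate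
13 | methyl (2E,5S,8E)-5-[(tert-butyldimethylsilyl)oxy]-10,10-dimethoxy-3,7,7-trimethyl-2-[4-(trimethylsilyl)but-3-yn-1-yl]deca-2,8-dienoate | COC(OC)/C=C/C(C)(C)C[C@H](O[Si](C)(C)C(C)(C)C)C/C(C)=C(\CCC#C[Si](C)(C)C)C(=O)OC | intermediate
14 | (3E,6S,9E)-6-[(tert-butyldimethylsilyl)oxy]-11,11-dimethoxy-4,8,8-trimethyl-1-(trimethylsilyl)-2-[(trimethylsilyl)methyl]-3-[4-(trimethylsilyl)but-3-yn-1-yl]undeca-3,9-dien-2-ol (bis(silylmethyl) carbinol, not isolated) | COC(OC)/C=C/C(C)(C)C[C@H](O[Si](C)(C)C(C)(C)C)C/C(C)=C(\CCC#C[Si](C)(C)C)C(O)(C[Si](C)(C)C)C[Si](C)(C)C | intermediate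
15 | (2E,6S,8E)-6-[(tert-butyldimethylsilyl)oxy]-1,1-dimethoxy-4,4,8-trimethyl-10-methylidene-9-[4-(trimethylsilyl)but-3-yn-1-yl]-11-(trimethylsilyl)undeca-2,8-diene | COC(OC)/C=C/C(C)(C)C[C@H](O[Si](C)(C)C(C)(C)C)C/C(C)=C(\CCC#C[Si](C)(C)C)C(=C)C[Si](C)(C)C | intermediate
16 | lithium acetylide of 15 (alkynyl SiMe3 replaced by Li, not isolated) | COC(OC)/C=C/C(C)(C)C[C@H](O[Si](C)(C)C(C)(C)C)C/C(C)=C(\CCC#C[Li])C(=C)C[Si](C)(C)C | intermediate
17 | methyl (6E,9S,12E)-9-[(tert-butyldimethylsilyl)oxy]-14,14-dimethoxy-7,11,11-trimethyl-6-[3-(trimethylsilyl)prop-1-en-2-yl]tetradeca-6,12-dien-2-ynoate | COC(OC)/C=C/C(C)(C)C[C@H](O[Si](C)(C)C(C)(C)C)C/C(C)=C(\CCC#CC(=O)OC)C(=C)C[Si](C)(C)C | intermediate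
18 | lithium methyl(alkenyl)cuprate from syn addition to 17 (Cu on C14, cis to the new methyl, not isolated) | COC(OC)/C=C/C(C)(C)C[C@H](O[Si](C)(C)C(C)(C)C)C/C(C)=C(\CC/C(C)=C(/[Cu-]C)C(=O)OC)C(=C)C[Si](C)(C)C.[Li+] | intermediate
19 | methyl (2Z,6E,9S,12E)-9-[(tert-butyldimethylsilyl)oxy]-14,14-dimethoxy-3,7,11,11-tetramethyl-6-[3-(trimethylsilyl)prop-1-en-2-yl]tetradeca-2,6,12-trienoate | COC(OC)/C=C/C(C)(C)C[C@H](O[Si](C)(C)C(C)(C)C)C/C(C)=C(\CC/C(C)=C\C(=O)OC)C(=C)C[Si](C)(C)C | intermediate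
20 | methyl (2Z,6E,9S,12E)-9-[(tert-butyldimethylsilyl)oxy]-3,7,11,11-tetramethyl-14-oxo-6-[3-(trimethylsilyl)prop-1-en-2-yl]tetradeca-2,6,12-trienoate | O=C/C=C/C(C)(C)C[C@H](O[Si](C)(C)C(C)(C)C)C/C(C)=C(\CC/C(C)=C\C(=O)OC)C(=C)C[Si](C)(C)C | intermediate
21 | methyl (13Z)-2α-[(tert-butyldimethylsilyl)oxy]-6α-formyl-17-(trimethylsilyl)labda-8,13-dien-15-oate (5α-H, 10β-CH3) | C[Si](C)(C)CC=1C[C@H](C=O)[C@H]2C(C)(C)C[C@H](O[Si](C)(C)C(C)(C)C)C[C@]2(C)C=1CC/C(C)=C\C(=O)OC | intermediate
22 | methyl (13Z)-2α-[(tert-butyldimethylsilyl)oxy]-17-(trimethylsilyl)labda-8,13-dien-15-oate | C[Si](C)(C)CC=1CC[C@H]2C(C)(C)C[C@H](O[Si](C)(C)C(C)(C)C)C[C@]2(C)C=1CC/C(C)=C\C(=O)OC | intermediate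
23 | methyl (13Z)-2α-[(tert-butyldimethylsilyl)oxy]labda-8(17),13-dien-15-oate (9α-H, not isolated) | C=C1CC[C@H]2C(C)(C)C[C@H](O[Si](C)(C)C(C)(C)C)C[C@]2(C)[C@H]1CC/C(C)=C\C(=O)OC | intermediate
24 | methyl (13Z)-2α-hydroxylabda-8(17),13-dien-15-oate | C=C1CC[C@H]2C(C)(C)C[C@H](O)C[C@]2(C)[C@H]1CC/C(C)=C\C(=O)OC | intermediate
25 | methyl (13Z)-2-oxolabda-8(17),13-dien-15-oate | C=C1CC[C@H]2C(C)(C)CC(=O)C[C@]2(C)[C@H]1CC/C(C)=C\C(=O)OC | intermediate
26 | methyl (13Z)-2β-hydroxylabda-8(17),13-dien-15-oate | C=C1CC[C@H]2C(C)(C)C[C@@H](O)C[C@]2(C)[C@H]1CC/C(C)=C\C(=O)OC | intermediate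
27 | (13Z)-2β-hydroxylabda-8(17),13-dien-15-oic acid | C=C1CC[C@H]2C(C)(C)C[C@@H](O)C[C@]2(C)[C@H]1CC/C(C)=C\C(=O)O | intermediate
28 | acetic (13Z)-2β-acetoxylabda-8(17),13-dien-15-oic anhydride (not isolated) | C=C1CC[C@H]2C(C)(C)C[C@@H](OC(C)=O)C[C@]2(C)[C@H]1CC/C(C)=C\C(=O)OC(C)=O | intermediate
29 | (13Z)-2β-acetoxylabda-8(17),13-dien-15-oic acid, (2R,5S,9S,10S) | C=C1CC[C@H]2C(C)(C)C[C@@H](OC(C)=O)C[C@]2(C)[C@H]1CC/C(C)=C\C(=O)O | target

Total step count: 18. Longest linear sequence: 18 steps (from 1; all other inputs are commercial).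

Steps most likely to fail

Step 12. The cycloaddition may not start, because the inside C20 methyl twists the diene out of planarity and the C5–C10 bond joins a neopentyl carbon to a fully substituted one. It may also lose endo selectivity and give cis-fused material, or the diene may be desilylated by adventitious acid. The fallback raises the dienophile to a cation and sets out from acetal 19, bypassing step 11. TMSOTf (15 mol%) with 2,6-di-tert-butyl-4-methylpyridine in CH2Cl2 at −78 °C ionises the allylic acetal to a 1-methoxyallyl cation. This undergoes the stepwise ionic [4+2] addition known for unsaturated acetals: C10 attacks C5 first, then the enol ether carbon C6 closes onto C7. Recapture of methoxide should give methyl (13Z)-2α-[(tert-butyldimethylsilyl)oxy]-6α-(dimethoxymethyl)-17-(trimethylsilyl)labda-8,13-dien-15-oate F1. Mild hydrolysis (PPTS, wet acetone) returns the route at aldehyde 21.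

Step 8. The second addition to the hindered, tetrasubstituted enoate may stall, or the intermediate α-silyl ketone may be enolised instead of attacked. The fallback builds the C8 unit one carbon at a time from ester 13. DIBAL-H reduction gives (2E,5S,8E)-5-[(tert-butyldimethylsilyl)oxy]-10,10-dimethoxy-3,7,7-trimethyl-2-[4-(trimethylsilyl)but-3-yn-1-yl]deca-2,8-dien-1-ol F2. MnO2 oxidation gives the corresponding (2E,5S,8E)-deca-2,8-dienal F3. A single addition of TMSCH2MgCl to the far less hindered aldehyde, with neutral work-up, gives (3E,6S,9E)-6-[(tert-butyldimethylsilyl)oxy]-11,11-dimethoxy-4,8,8-trimethyl-1-(trimethylsilyl)-3-[4-(trimethylsilyl)but-3-yn-1-yl]undeca-3,9-dien-2-ol F4. Buffered Dess–Martin oxidation gives the α-silyl ketone, (3E,6S,9E)-6-[(tert-butyldimethylsilyl)oxy]-11,11-dimethoxy-4,8,8-trimethyl-1-(trimethylsilyl)-3-[4-(trimethylsilyl)but-3-yn-1-yl]undeca-3,9-dien-2-one F5. Wittig methylenation (Ph3P=CH2, THF) rejoins the route at diene 15.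

Step 1. Turnover at the vinyl group flanked by a quaternary carbon may be slow, so that the catalyst decays while the acetal partner is consumed by self-metathesis. The fallback replaces metathesis by carbonyl olefination and sets out from ester 1. Ozonolysis (O3, CH2Cl2, −78 °C; Me2S) gives methyl 3,3-dimethyl-4-oxobutanoate F6. Wittig reaction with (triphenylphosphoranylidene)acetaldehyde (toluene, 80 °C) gives methyl (4E)-3,3-dimethyl-6-oxohex-4-enoate F7. Acetalisation (HC(OMe)3, PPTS, MeOH) rejoins the route at acetal ester 3.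

Further compounds
F1 | step 12 | methyl (13Z)-2α-[(tert-butyldimethylsilyl)oxy]-6α-(dimethoxymethyl)-17-(trimethylsilyl)labda-8,13-dien-15-oate | C[Si](C)(C)CC=1C[C@H](C(OC)OC)[C@H]2C(C)(C)C[C@H](O[Si](C)(C)C(C)(C)C)C[C@]2(C)C=1CC/C(C)=C\C(=O)OC
F2 | step 8 | (2E,5S,8E)-5-[(tert-butyldimethylsilyl)oxy]-10,10-dimethoxy-3,7,7-trimethyl-2-[4-(trimethylsilyl)but-3-yn-1-yl]deca-2,8-dien-1-ol | COC(OC)/C=C/C(C)(C)C[C@H](O[Si](C)(C)C(C)(C)C)C/C(C)=C(\CCC#C[Si](C)(C)C)CO
F3 | step 8 | (2E,5S,8E)-5-[(tert-butyldimethylsilyl)oxy]-10,10-dimethoxy-3,7,7-trimethyl-2-[4-(trimethylsilyl)but-3-yn-1-yl]deca-2,8-dienal | COC(OC)/C=C/C(C)(C)C[C@H](O[Si](C)(C)C(C)(C)C)C/C(C)=C(\CCC#C[Si](C)(C)C)C=O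
F4 | step 8 | (3E,6S,9E)-6-[(tert-butyldimethylsilyl)oxy]-11,11-dimethoxy-4,8,8-trimethyl-1-(trimethylsilyl)-3-[4-(trimethylsilyl)but-3-yn-1-yl]undeca-3,9-dien-2-ol (epimers at C2) | COC(OC)/C=C/C(C)(C)C[C@H](O[Si](C)(C)C(C)(C)C)C/C(C)=C(\CCC#C[Si](C)(C)C)C(O)C[Si](C)(C)C
F5 | step 8 | (3E,6S,9E)-6-[(tert-butyldimethylsilyl)oxy]-11,11-dimethoxy-4,8,8-trimethyl-1-(trimethylsilyl)-3-[4-(trimethylsilyl)but-3-yn-1-yl]undeca-3,9-dien-2-one | COC(OC)/C=C/C(C)(C)C[C@H](O[Si](C)(C)C(C)(C)C)C/C(C)=C(\CCC#C[Si](C)(C)C)C(=O)C[Si](C)(C)C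
F6 | step 1 | methyl 3,3-dimethyl-4-oxobutanoate | COC(=O)CC(C)(C)C=O
F7 | step 1 | methyl (4E)-3,3-dimethyl-6-oxohex-4-enoate | COC(=O)CC(C)(C)/C=C/C=O
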